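Of the constants the earlier runs could give me, I kept a ratio of two readings rather than a rate constant.

| flask | starting material | second substrate | gas | remark | time |
|---|---|---|---|---|---|
| grey | 0.0091 M | 1 equiv (fed, over 80 min) | 7.2 mM (held) | run made earlier; the fed solution adds 0.50 times the starting volume |  |
| amber | 0.032 M | 1 equiv (fed, over 80 min) | 7.2 mM (held) | run made earlier; the fed solution adds 0.50 times the starting volume |  |
| eta | 0.012 M | 1.00 equiv | 7.2 mM | everything together at the start, the whole solution of second substrate included, so that from the start the volume is larger by 0.50 times the starting volume | 80 min |
| beta | 0.050 M | 1.00 equiv (fed, over 80 min) | 7.2 mM (held) | the fed solution adds 0.50 times the starting volume | 80 min |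

| run | time / min | target / % | starting material / % |
|---|---|---|---|
| grey | 2.50 | 1.5 | 99.2 |
| grey | 8.00 | 4.5 | 94.9 |
| grey | 15.0 | 7.7 | 94.1 |
| grey | 20.0 | 7.9 | 92.2 |
| grey | 30.0 | 13.0 | 87.2 |
| grey | 40.0 | 14.3 | 86.0 |
| amber | 2.50 | 2.0 | 99.4 |
| amber | 8.00 | 1.8 | 96.4 |
| amber | 15.0 | 7.2 | 95.6 |
| amber | 20.0 | 8.2 | 92.1 |
| amber | 30.0 | 10.4 | 87.3 |
| amber | 40.0 | 15.2 | 85.1 |

(readings scatter by 1 percentage point)

- amounts are per litre of the starting volume; all of the dose is in the solution fed
- at the start none of the gas is in solution
- where the amount of starting material changes, what is given in equivalents or mol% on it follows

- which one finishes higher in amount of target, in percent of the starting material charged ("neither" within 2 percentage points) (eta / beta / neither)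
- amount of target at the end, in percent of the starting material charged, eta
- amount of target at the end, in percent of the starting material charged, beta

Amber held 3.52 times the starting material of grey, yet at 40.0 min grey stood at 14.3% of its charge in target and amber at 15.2%. That looked contradictory until I counted in fractions of the charge: with everything else it needs held steady, a step first order in starting material moves the same fraction of it whatever the amount, and dilution changes no fraction. In grey and amber alike, target also ran behind the feed, with half of the second substrate in by that time, so I gave eta and beta one curve.

Averaged over both runs, target stood at 8.05% at 20.0 min and 14.8% at 40.0 min. If the gap to a ceiling shrinks by one factor in each equal interval (pseudo-first-order in the gap), the reading at twice the time over the first reading is one plus that factor. This gave 83.2%: the gap factor, the share of the gap that survives one interval. A ceiling at the full charge requires 92.0%, so my reading, lower, hinted at a ceiling below the charge, though a scatter of 1 percentage point left that loose. Doubling the time again multiplies by one plus the factor squared, so I reckoned 25.0% for both flasks at 80 min.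

The forecast, higher than my figure, gave 27% for eta and 27% for beta, with neither ahead: “Eta's early full dose and beta's feed should make no difference”.

Eta ended at 21.1% and beta at 20.8%, so neither finished higher, and my figure stood 3.9 points too high.

    starting material + coupling partner ⇌ target (K = 48.0 M⁻¹, k = 0.0130 M⁻¹ s⁻¹)
    second substrate + coupling partner ⇌ second product (K = 2900 M⁻¹, k = 0.0180 M⁻¹ s⁻¹)
    gas ⇌ coupling partner, rate k3*(csat - [coupling partner]) (kL = 0.0320 s⁻¹)

Left until 800 min, eta held 25.7% and beta 25.7% in target, with 74.3% of eta's starting material still there. Dividing eta's 14.8% at 40.0 min by one plus the gap factor gives 8.08% for the same flask at 20 min, and that flask, read then, held 8.85%.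

(Readings and results stem from a simulated flask for an exercise; the scatter is artificial.)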